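Of the 3 questions, the one on how much substrate has reacted needs the most thought, so we follow what is left of the catalyst at each step of the time ladder and count the product afterwards.

the same everywhere: left-handed substrate 0.10 M; right-handed substrate 0.10 M; free catalyst 20 mM

|  | reagent | impurity | remark | time |
|---|---|---|---|---|
| north | 0.080 M | 2 mM | run made earlier |  |
| east | 0.080 M | 8.2 mM | run made earlier |  |
| north-west | 0.12 M | 4.1 mM | run made earlier |  |
| flask | 0.0800 M | 4.1 mM |  | 6.0 min |

| run | time / min | left-handed product / % | right-handed product / % |
|---|---|---|---|
| north | 1.00 | 0.6 | 0.7 |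
| north | 2.00 | 1.7 | 2.0 |
| north | 3.00 | 2.0 | 2.5 |
| north | 4.00 | 3.0 | 3.3 |
| north | 5.00 | 3.5 | 3.9 |
| north | 6.00 | 4.1 | 3.9 |
| north | 8.00 | 5.4 | 5.6 |
| east | 0.417 | 0.2 | 0 |
| east | 1.00 | 0.6 | 0.4 |
| east | 2.00 | 0.5 | 1.2 |
| east | 3.00 | 1.9 | 1.5 |
| east | 4.00 | 1.5 | 2.1 |
| east | 6.00 | 3.0 | 2.5 |
| east | 8.00 | 3.3 | 3.6 |
| north-west | 0.667 | 0.1 | 0.8 |
| north-west | 2.00 | 1.4 | 2.1 |
| north-west | 3.00 | 2.5 | 3.0 |
| north-west | 5.00 | 3.5 | 4.6 |
| north-west | 8.00 | 5.4 | 7.1 |

(standard deviation of a reading: 0.3 percentage points)

- free catalyst is single-handed; left-handed substrate and right-handed substrate are mirror images of each other, charged as a racemate, each of them at the stated concentration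
- the analysis behind the earlier runs scatters by 0.3 percentage points, standard deviation
- steps thought possible: free catalyst + right-handed substrate <-> catalyst intermediate B; reagent + free catalyst -> spent catalyst B; reagent + catalyst intermediate B -> free catalyst + right-handed product; 2 free catalyst -> spent catalyst C; reagent + catalyst intermediate A -> free catalyst + left-handed product; free catalyst + left-handed substrate <-> catalyst intermediate A; free catalyst + impurity -> spent catalyst A
- an excess is the difference of the two amounts in percent of their sum
- an excess is below zero if the other one leads

- excess of left-handed product over right-handed product in the product at 20 s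
- excess of left-handed product over right-handed product in the product at 6.0 min
- part of the left-handed substrate and right-handed substrate charged together that has reacted at 6.0 min

On the first rung the impurity takes catalyst one for one, leaving 79.5 % of it working in this flask, against 90.0 % in the north run and 59.0 % in the east run. The readings show no lag beyond their scatter, so we take this loss as over before the first samples. The products at 8.00 min in those runs, 11.0 % and 6.90 %, stand in a ratio of 1.59, near the working ratio of 1.53.

On the next rung the working catalyst binds substrate. Per working catalyst, the north-west run reads 1.44 times the north run's right-handed product at 8.00 min, on 1.50 times the reagent. We read this as catalyst sitting on right-handed substrate and waiting for reagent, with catalyst intermediate B as a resting state. So we expect a quick loss of substrate that is not product: the hold, the surviving catalyst as a fraction of both substrates charged, 7.95 %.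

The last rung is product, which the runs show growing over minutes. Scaling the north run by time and working catalyst gives 7.29 % by 6.0 min, which leaves 81.8 % of the reagent. Our reckoning for substrate reacted is therefore 15.2 %. The north run's excess at 8.00 min, −1.82 %, cannot be told from zero at a scatter of 0.3 percentage points on each reading, so we expect a small excess late in this flask.

The forecast gives excesses of −6 % at 20 s and −3 % at 6.0 min, and 7.3 % reacted at 6.0 min, holding that “Rate scales roughly with catalyst left after stoichiometric poisoning”. Its last figure has the size of our product, and ours differs by adding the hold.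

The flask gives excesses of −10.1 % at 20 s and 0.317 % at 6.0 min, and 14.7 % reacted at 6.0 min.

    free catalyst + right-handed substrate ⇌ catalyst intermediate B (K = 280 M⁻¹, k = 7.19 M⁻¹ s⁻¹)
    reagent + free catalyst → spent catalyst B (k = 0.0184 M⁻¹ s⁻¹)
    reagent + catalyst intermediate B → free catalyst + right-handed product (k = 0.0203 M⁻¹ s⁻¹)
    2 free catalyst → spent catalyst C (k = 0.0830 M⁻¹ s⁻¹)
    reagent + catalyst intermediate A → free catalyst + left-handed product (k = 0.219 M⁻¹ s⁻¹)
    free catalyst + left-handed substrate ⇌ catalyst intermediate A (K = 83.0 M⁻¹, k = 0.485 M⁻¹ s⁻¹)
    free catalyst + impurity → spent catalyst A (k = 150 M⁻¹ s⁻¹)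

At 6.00 min this flask holds 3.65 % left-handed product and 3.63 % right-handed product, so 7.42 % of the substrates has reacted without becoming product, beside a hold of 7.95 %. For the neighbouring flask with 0.010 M of impurity, the hold is 5.00 %. That neighbour has 9.36 % reacted and 4.67 % as product, which leaves 4.70 % reacted without becoming product.

The runs come from a simulation with made-up constants; the scatter is artificial.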